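The data were computed on assumed constants; the scatter is artificial.

I counted everything as a fraction of the first end groups charged, and took each link and each ring to use one first and one second end group.

| flask | first end groups | second end groups | protic impurity | temperature | remark | time |
|---|---|---|---|---|---|---|
| dusk | 0.23 M | 0.225 M | 0.0115 M | −10 °C | run made earlier |  |
| winter | 0.23 M | 0.225 M | 0.016 M | 5 °C | run made earlier |  |
| summer | 0.23 M | 0.225 M | 0.025 M | −10 °C | run made earlier |  |
| dawn | 0.23 M | 0.11 M | 0.0115 M | 5 °C | run made earlier |  |
| birch | 0.23 M (fed, over 6.0 h) | 0.225 M | 0.0115 M |  | the addition at −35 °C, then warmed to 5 °C; the feed brings no volume worth counting | 8.0 h |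
| oak | 0.23 M (in portions, 2, over 6.0 h) | 0.225 M | 0.0115 M | 5 °C | first portion at the start, last at 6.0 h | 8.0 h |
| larch | 0.23 M | 0.225 M | 0.0115 M | 5 °C | everything together at the start | 8.0 h |
| cedar | 0.23 M (fed, over 6.0 h) | 0.225 M | 0.0115 M | 5 °C | all else is in the flask from the start; the feed brings no volume worth counting | 8.0 h |
| maple | 0.23 M | 0.225 M | 0.0115 M |  | everything together at the start at −35 °C, warmed to 5 °C at 6.0 h | 8.0 h |

| run | time / h | links / % | rings / % |
|---|---|---|---|
| dusk | 2.00 | 46.7 | 18.3 |
| dusk | 4.00 | 51.9 | 24.5 |
| dusk | 6.00 | 54.7 | 27.6 |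
| dusk | 8.00 | 56.0 | 32.1 |
| dusk | 10.0 | 55.0 | 31.9 |
| winter | 2.00 | 39.3 | 45.3 |
| winter | 4.00 | 41.0 | 48.2 |
| winter | 6.00 | 39.8 | 50.2 |
| winter | 8.00 | 38.5 | 51.5 |
| winter | 10.0 | 40.9 | 52.4 |
| summer | 2.00 | 44.4 | 19.0 |
| summer | 5.00 | 52.6 | 26.7 |
| summer | 8.00 | 53.5 | 31.6 |
| summer | 12.0 | 53.5 | 33.4 |
| summer | 20.0 | 54.0 | 35.5 |
| dawn | 0.833 | 13.1 | 34.3 |
| dawn | 1.33 | 12.8 | 32.3 |
| dawn | 2.50 | 12.5 | 35.0 |
| dawn | 5.00 | 13.4 | 33.9 |
| dawn | 10.0 | 16.4 | 32.7 |

(scatter of a reading: 1 percentage point)

- the flask with the highest share of links in links plus rings ("all alike" if they lie within 1.5 percentage points) (birch / oak / larch / cedar / maple / all alike)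
- share of links in links plus rings at the end, birch
- share of links in links plus rings at the end, oak
- share of links in links plus rings at the end, larch
- share of links in links plus rings at the end, cedar
- share of links in links plus rings at the end, maple

- the numbers in the tables scatter by 1 percentage point (one standard deviation)

1. Winter and dawn looked nearly the same: both ran at 5 °C with the same first end groups and similar protic impurity (0.016 M and 0.0115 M). But dawn held 47.8% of second end groups against 97.8% in winter, about half.

2. Dawn's links plus rings reached 49.1% at its last reading, which within the scatter is its charge of second end groups, the limiting reagent there.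

3. Links over rings read 0.781 at winter's last reading and 0.405 over all of dawn, again about half. So I took the link rate to be first order in second end groups, relative to the ring rate.

4. As second end groups ran down, I took their mean as half the charge. Dawn then gave 59.0%. I call this the crossover fraction, the second end groups left, as a fraction of the first ends charged, at which links and rings form equally fast. Their ratio at any moment is then the second end groups left over this fraction, a selectivity factor. Winter, read separately, gave 62.7%.

5. Dusk, at −10 °C, read roughly 28.4%, lower than at 5 °C, so cold favoured links.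

6. For larch my reckoning gave a share of links of 45.3%. I expected maple and birch above that, and put no number on them.

7. The forecast chose maple, with 52% for maple, 48% for birch, 44.5% for oak, 43.5% for larch and 44% for cedar, holding that “feeding first ends at constant temperature changes almost nothing”. Its larch figure was lower than mine.

    first end groups + second end groups → links (k = 0.00356 M⁻¹ s⁻¹, Ea = 57.0 kJ mol⁻¹)
    first end groups + second end groups → rings, rate k2*[first end groups] as long as [second end groups] is above zero (k = 4.42 × 10⁻⁴ s⁻¹, Ea = 90.0 kJ mol⁻¹)
    first end groups ⇌ dormant form (K = 3.90, k = 1.77 × 10⁻⁴ s⁻¹, Ea = 94.0 kJ mol⁻¹, ΔH = 2.00 kJ mol⁻¹)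
    second end groups + protic impurity → quenched reagent (k = 0.00295 M⁻¹ s⁻¹, Ea = 48.0 kJ mol⁻¹)
    second end groups → decomposition product (k = 6.14 × 10⁻⁸ s⁻¹, Ea = 109 kJ mol⁻¹)
    (constants at 5 °C)

Maple came out highest at 54.5%, against 50.7% for birch, 44.5% for oak, 43.8% for larch and 43.7% for cedar. In maple, second end groups went into links 20 times as fast as into rings at the start, but 1.3 times as fast at 6.03 h, just after warming. Maple, still at −35 °C at 5.00 h, held links 18.3% and rings 1.03% of the first ends charged. For larch, at 5 °C, the crossover fraction 59.0% had given 45.3%, and larch stood at 43.8%.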